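(The earlier runs and the new flask are calculated for an exercise, and the scatter is random.)

| setting | alder | maple | cedar | flask |
|---|---|---|---|---|
| substrate | 0.020 M | 0.020 M | 0.030 M | 0.020 M |
| reagent | 0.025 M | 0.10 M | 0.050 M | 0.0500 M |
| remark | run made earlier | run made earlier | run made earlier |  |
| time |  |  |  | 5.0 min |

- alder (time / min: product / %): 0.500: 58.1; 0.667: 62.1; 1.00: 64.0; 1.50: 65.1; 2.50: 64.5; 4.00: 64.4; 6.00: 64.7
- maple (time / min: product / %): 0.333: 75.6; 1.00: 80.2; 1.50: 78.2; 2.50: 78.8; 4.00: 81.1; 5.00: 78.4; 6.00: 79.9
- cedar (time / min: product / %): 0.500: 63.4; 1.50: 65.3; 3.00: 65.9; 4.00: 64.8; 6.00: 64.4

(scatter of a reading: 1 percentage point)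

- in percentages every species weighs as the substrate in it: one homo dimer counts as two
- reactions considered so far: 2 substrate -> homo dimer; substrate + reagent -> product
- the reaction counts as stopped when no species that holds the substrate changes by six tenths of a point or more over the second half of the time

1. at 5.0 min, what has stopped the reaction, if anything has (the reagent has run out first / all of the substrate has reacted / it is still moving)
2. how much product there is at 5.0 min, in percent of the substrate charged

**Open books.** Hold one balance fixed: every unit of substrate charged stands as substrate, product or homo dimer. Keep the ledger on the substrate, the limiting reagent of this flask, whose 0.020 M faces 0.0500 M of reagent.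

**First entry.** Close the substrate line. Alder's last 4 readings average 64.7% and stay flat from 1.50 min, though that product took 0.0129 M of the 0.025 M reagent. So expect the flask's substrate line closed by 5.0 min.

**Second entry.** Split what closed. Divide one rate by the other and time drops out: product gained per substrate lost to dimer rises with reagent and falls with substrate. Call w the product share over the dimer share at the stop. Alder gives 1.83; maple, averaging 79.4%, gives 3.86. The flask's reagent charge is the geometric mean of the alder and maple charges, and all three share one substrate charge, so take the geometric mean of the two w and multiply it by that substrate charge: this is the split capacity W 0.0532 M, which I assume roughly constant at this reagent charge. Cedar, at that reagent and averaging 65.1%, reads 0.0560 M. My reckoning, W/(W + substrate charge), books 72.7% as product.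

**The forecast.** It says that all of the substrate has reacted, with 73% product, noting: “The product route looks roughly half order in reagent”.

**The flask.** Here all of the substrate has reacted: at 5.0 min, the flask holds substrate 0%, product 72.4%, homo dimer 27.6%.

    2 substrate → homo dimer (k = 2.32 M⁻¹ s⁻¹)
    substrate + reagent → product, rate k2*[substrate]*[reagent]^0.5 (k = 0.517 M⁻⁰·⁵ s⁻¹)

**The neighbour.** Read W back from the flask: 0.0525 M. Carry the earlier 0.0532 M to the flask with 0.034 M substrate and the same reagent: W/(W + substrate charge) books 61.0%. That neighbour ends with substrate at 0%, reagent at 58% of its charge, and product at 61.3%.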